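**Plan**

1. Retrosynthetic cuts (labdane numbering: decalin C1–C10, chain C11–C15, butenolide carbinol C16): C13=C14 (cross-metathesis, frees the (R)-allylbutenolide); C9–C11 (B-alkyl Suzuki at a C8=C9 enol triflate); C5–C6 of ring B (reductive coupling of two carbonyl carbons); C8–C9 (crotylboration); C10–allyl (Pd allylation of ring A).
2. Enabling feature: C5, the A/B ring-fusion CH, sits between two carbons without hydrogen (gem-dimethyl C4, quaternary C10), so it is the carbonyl carbon of 2,2,6-trimethylcyclohexanone. C6 is a plain ring-B CH2 that can be carried as an aldehyde. Low-valent titanium joins these two electrophilic carbons, closes ring B, and the alkene can only lie at C5=C6.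
3. Forward order: ring A is bought; C10 is set; the C9–C6 chain is added; ring B closes at C5–C6; C5–H is installed; the C9 ketone becomes the tetrasubstituted C8=C9 alkene carrying C11–C13; the enal is made and joined last to the butenolide, itself made by singlet-oxygen dearomatisation of 3-furanmethanol.
4. Stereochemistry: C10 from Pd/(R)-t-BuPHOX decarboxylative allylation; C5 from radical hydrogen-atom transfer anti to the axial methyls on C4 and C10 (trans-decalin); C16 from chiral phosphoric acid allylboration; the E enal from thermodynamic control in metathesis.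

Key step: step 9

Remark (assumption): the C8 and C9 centres created in step 5 are carried as a diastereomer mixture and left undefined in the SMILES, because C9 becomes a ketone in step 11 and C8 trigonal in step 12.

**Route**

Step 1
Reactants: 1 2,2,6-trimethylcyclohexan-1-one
Product: 3 prop-2-en-1-yl 2,6,6-trimethylcyclohex-1-en-1-yl carbonate, via lithium enolate 2 (not isolated)
Conditions: LiHMDS, THF, 0 °C; then allyl chloroformate, −78 °C → rt
Reagents that add atoms: allyl chloroformate, C=CCOC(Cl)=O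
Why: Only one α-carbon of the ketone carries hydrogen, so a single tetrasubstituted lithium enolate forms, and this hindered enolate is acylated on oxygen (enol carbonate formation); the product has no stereocentre.

Step 2
Reactants: 3 prop-2-en-1-yl 2,6,6-trimethylcyclohex-1-en-1-yl carbonate
Product: 4 (2R)-2,6,6-trimethyl-2-(prop-2-en-1-yl)cyclohexan-1-one
Conditions: Pd2(dba)3 (2.5 mol %), (R)-t-BuPHOX (6 mol %), THF, 25 °C
Reagents that add atoms: none
Why: Decarboxylative asymmetric allylic alkylation (Tsuji–Stoltz type): Pd(0) ionises the allyl carbonate, CO2 leaves and the enolate recombines with the π-allyl-Pd unit inside the chiral PHOX pocket, which selects the enolate face and should set quaternary C10 as R (the R ligand is chosen because the S ligand gives S ketones in the 2-allyl-2-methylcyclohexanone series).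

Step 3
Reactants: 4 (2R)-2,6,6-trimethyl-2-(prop-2-en-1-yl)cyclohexan-1-one
Product: 5 (2R)-2,6,6-trimethyl-2-[(1E)-prop-1-en-1-yl]cyclohexan-1-one
Conditions: Pd(dba)2 (1 mol %), P(t-Bu)3 (1 mol %), i-PrCOCl (1 mol %), toluene, 80 °C
Reagents that add atoms: none
Why: Pd–H catalysed one-position alkene isomerisation (hydropalladation/β-hydride elimination) moves the double bond next to C10 and stops there because C10 has no hydrogen; the quaternary centre is not involved.

Step 4
Reactants: 5 (2R)-2,6,6-trimethyl-2-[(1E)-prop-1-en-1-yl]cyclohexan-1-one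
Product: 7 (1R)-1,3,3-trimethyl-2-oxocyclohexane-1-carbaldehyde, via secondary ozonide 6 (not isolated)
Conditions: O3, CH2Cl2, −78 °C; then Me2S, −78 °C → rt
Reagents that add atoms: ozone, [O-][O+]=O
Why: Ozonolysis (Criegee mechanism) cleaves the only C=C and leaves C9 as an aldehyde without α-hydrogen, so C10 cannot epimerise.

Step 5
Reactants: 7 (1R)-1,3,3-trimethyl-2-oxocyclohexane-1-carbaldehyde
Product: 9 (2R)-2-(1-hydroxy-2-methylbut-3-en-1-yl)-2,6,6-trimethylcyclohexan-1-one, via pinacol borate ester 8 (not isolated)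
Conditions: (E)-crotylB(pin), toluene, 50 °C; then aq. NaHCO3
Reagents that add atoms: (E)-crotylboronic acid pinacol ester, C/C=C/CB1OC(C)(C)C(C)(C)O1
Why: Hoffmann-type crotylboration through a closed chair transition state adds C8 (with its methyl), C7 and C6 in one step and only at the aldehyde, the ring ketone being shielded by two quaternary neighbours; C8/C9 should be anti, and the facial selectivity relative to C10 is left uncontrolled because both centres are erased in steps 11 and 12.

Step 6
Reactants: 9 (2R)-2-(1-hydroxy-2-methylbut-3-en-1-yl)-2,6,6-trimethylcyclohexan-1-one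
Product: 10 (2R)-2-(1-{[tert-butyl(dimethyl)silyl]oxy}-2-methylbut-3-en-1-yl)-2,6,6-trimethylcyclohexan-1-one
Conditions: TBSOTf, 2,6-lutidine, CH2Cl2, −78 → 0 °C
Reagents that add atoms: tert-butyldimethylsilyl trifluoromethanesulfonate, CC(C)(C)[Si](C)(C)OS(=O)(=O)C(F)(F)F
Why: Silyl triflate silylation of the hindered secondary alcohol under non-basic conditions avoids retro-aldol cleavage and makes the C9 oxygen inert to borane, oxidant and titanium.

Step 7
Reactants: 10 (2R)-2-(1-{[tert-butyl(dimethyl)silyl]oxy}-2-methylbut-3-en-1-yl)-2,6,6-trimethylcyclohexan-1-one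
Product: 12 (2R)-2-(1-{[tert-butyl(dimethyl)silyl]oxy}-4-hydroxy-2-methylbutyl)-2,6,6-trimethylcyclohexan-1-one, via B-alkyl-9-BBN adduct 11 (not isolated)
Conditions: 9-BBN, THF, 0 °C → rt; then aq. NaOAc, H2O2, 0 °C
Reagents that add atoms: hydrogen peroxide, OO
Why: Anti-Markovnikov hydroboration of the monosubstituted alkene by 9-BBN and oxidation of the C–B bond place the hydroxyl on terminal C6; the ring ketone, flanked by two quaternary carbons, should not be reduced.

Step 8
Reactants: 12 (2R)-2-(1-{[tert-butyl(dimethyl)silyl]oxy}-4-hydroxy-2-methylbutyl)-2,6,6-trimethylcyclohexan-1-one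
Product: 13 4-{[tert-butyl(dimethyl)silyl]oxy}-3-methyl-4-[(1R)-1,3,3-trimethyl-2-oxocyclohexyl]butanal
Conditions: Dess–Martin periodinane, NaHCO3, CH2Cl2, 0 °C → rt
Reagents that add atoms: none
Why: Dess–Martin oxidation converts the primary alcohol into the C6 aldehyde under buffered conditions that leave the silyl ether and the hindered ketone untouched.

Step 9
Reactants: 13 4-{[tert-butyl(dimethyl)silyl]oxy}-3-methyl-4-[(1R)-1,3,3-trimethyl-2-oxocyclohexyl]butanal
Product: 15 tert-butyl(dimethyl){[(8aS)-2,5,5,8a-tetramethyl-1,2,3,5,6,7,8,8a-octahydronaphthalen-1-yl]oxy}silane, via titanium pinacolate 14 (not isolated)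
Conditions: TiCl3(DME)1.5, Zn–Cu, DME, reflux; 13 added by syringe pump over 30 h (high dilution)
Reagents that add atoms: none
Why: McMurry coupling: low-valent titanium transfers single electrons to both carbonyl groups (the aldehyde first), the C6 ketyl joins C5 of the ketone on the titanium surface to give pinacolate 14, and at reflux both C–O bonds are cleaved to leave the C5=C6 alkene. The closest known reaction type is the intramolecular titanium-mediated keto-aldehyde coupling to cycloalkenes. Ring B (C5–C6–C7–C8–C9–C10) closes as a six-membered ring by attack of the C6 ketyl on the C5 carbonyl, formally a 6-exo-trig closure. No stereocentre is created here: C5 becomes trigonal and is set in step 10, while C10 is untouched. The step needs cyclisation instead of intermolecular coupling and a single alkene position: the 1,6-spacing of the carbonyls, the branching at C8, C9 and C10 (Thorpe–Ingold effect) and slow addition favour the first, and the absence of hydrogen on C4 and C10 fixes the double bond at C5=C6. The C9 oxygen, masked as a silyl ether, is the only other functional group and is inert to the reagent.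

Step 10
Reactants: 15 tert-butyl(dimethyl){[(8aS)-2,5,5,8a-tetramethyl-1,2,3,5,6,7,8,8a-octahydronaphthalen-1-yl]oxy}silane
Product: 16 tert-butyl(dimethyl){[(4aS,8aS)-2,5,5,8a-tetramethyldecahydronaphthalen-1-yl]oxy}silane
Conditions: Mn(dpm)3 (10 mol %), PhSiH3, t-BuOOH, i-PrOH, 22 °C
Reagents that add atoms: none
Why: Metal-hydride hydrogen-atom-transfer hydrogenation (Mukaiyama/Shenvi type): Mn–H transfers H• to C6 to give the tertiary C5 radical, which should accept its hydrogen on the α face, anti to the axial methyl groups on C4 and C10, so that C5 becomes S and the ring fusion trans.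

Step 11
Reactants: 16 tert-butyl(dimethyl){[(4aS,8aS)-2,5,5,8a-tetramethyldecahydronaphthalen-1-yl]oxy}silane
Product: 18 (4aS,8aS)-2,5,5,8a-tetramethyloctahydronaphthalen-1(2H)-one, via free decalinol 17 (not isolated)
Conditions: CrO3, aq. H2SO4 (Jones reagent), acetone, 0 °C → rt
Reagents that add atoms: none
Why: Jones reagent removes the silyl group by acid hydrolysis and oxidises the freed secondary alcohol to the C9 ketone in one pot (oxidative desilylation); C10 is quaternary and C5 is not α to the ketone, so neither can epimerise, and the C8 epimers are of no consequence.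

Step 12
Reactants: 18 (4aS,8aS)-2,5,5,8a-tetramethyloctahydronaphthalen-1(2H)-one
Product: 20 (4aS,8aS)-2,5,5,8a-tetramethyl-3,4,4a,5,6,7,8,8a-octahydronaphthalen-1-yl trifluoromethanesulfonate, via potassium enolate 19 (not isolated)
Conditions: KHMDS, THF, −78 → 0 °C; then PhNTf2, −78 °C → rt
Reagents that add atoms: N-phenylbis(trifluoromethanesulfonimide), O=S(=O)(N(c1ccccc1)S(=O)(=O)C(F)(F)F)C(F)(F)F
Why: Only C8 bears an α-hydrogen, so KHMDS gives a single tetrasubstituted enolate, and O-sulfonylation (enol triflate formation) fixes the future C8=C9 double bond without regiochemical ambiguity.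

Step 13
Reactants: 20 (4aS,8aS)-2,5,5,8a-tetramethyl-3,4,4a,5,6,7,8,8a-octahydronaphthalen-1-yl trifluoromethanesulfonate; 21 4,4-diethoxybut-1-ene
Product: 23 (4aS,8aS)-1-(4,4-diethoxybutyl)-2,5,5,8a-tetramethyl-3,4,4a,5,6,7,8,8a-octahydronaphthalene, via alkyl-9-BBN reagent 22 (not isolated)
Conditions: 21, 9-BBN, THF, rt; then 20, PdCl2(dppf) (10 mol %), AsPh3, Cs2CO3, DMF/H2O, 60 °C
Reagents that add atoms: none
Why: B-alkyl Suzuki–Miyaura coupling: 9-BBN hydroborates 21 at its CH2 end, and oxidative addition of Pd(0) into the C9–OTf bond, base-assisted alkyl transfer from boron and reductive elimination attach C11–C13 and the acetal carbon to C9; no stereocentre is affected.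

Step 14
Reactants: 23 (4aS,8aS)-1-(4,4-diethoxybutyl)-2,5,5,8a-tetramethyl-3,4,4a,5,6,7,8,8a-octahydronaphthalene
Product: 24 4-[(4aS,8aS)-2,5,5,8a-tetramethyl-3,4,4a,5,6,7,8,8a-octahydronaphthalen-1-yl]butanal
Conditions: PPTS, acetone/H2O, 50 °C
Reagents that add atoms: water, O
Why: Mild acid-catalysed acetal hydrolysis releases the aldehyde without isomerising the tetrasubstituted C8=C9 alkene.

Step 15
Reactants: 24 4-[(4aS,8aS)-2,5,5,8a-tetramethyl-3,4,4a,5,6,7,8,8a-octahydronaphthalen-1-yl]butanal
Product: 25 2-methylidene-4-[(4aS,8aS)-2,5,5,8a-tetramethyl-3,4,4a,5,6,7,8,8a-octahydronaphthalen-1-yl]butanal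
Conditions: 37% aq. HCHO, pyrrolidine (10 mol %), propionic acid (10 mol %), i-PrOH, 45 °C
Reagents that add atoms: formaldehyde, C=O
Why: Amine-catalysed α-methylenation (Mannich condensation of the enamine with formaldehyde, then elimination of the amine) converts the CH2 next to the formyl group (C13) into the 1,1-disubstituted enal needed for metathesis.

Step 16
Reactants: 26 furan-3-ylmethanol
Product: 27 tert-butyl(furan-3-ylmethoxy)dimethylsilane
Conditions: TBSCl, imidazole, DMF, rt
Reagents that add atoms: tert-butyldimethylsilyl chloride, CC(C)(C)[Si](C)(C)Cl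
Why: Standard silylation of the primary alcohol protects it during photo-oxygenation, methylation and allylboration.

Step 17
Reactants: 27 tert-butyl(furan-3-ylmethoxy)dimethylsilane
Product: 29 4-({[tert-butyl(dimethyl)silyl]oxy}methyl)-5-hydroxyfuran-2(5H)-one, via furan endoperoxide 28 (not isolated)
Conditions: O2, hν (visible), rose bengal (cat.), i-Pr2NEt, CH2Cl2, −78 °C
Reagents that add atoms: dioxygen, O=O
Why: Dearomatisation of the furan: singlet oxygen adds across C2/C5 in a [4+2] cycloaddition and the hindered amine removes the less hindered bridgehead hydrogen of endoperoxide 28 (Kornblum–DeLaMare type fragmentation), which should place the lactone carbonyl away from, and the hemiacetal carbon next to, the CH2OSi group; the racemic lactol centre is erased in step 18.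

Step 18
Reactants: 29 4-({[tert-butyl(dimethyl)silyl]oxy}methyl)-5-hydroxyfuran-2(5H)-one
Product: 30 methyl (2Z)-4-{[tert-butyl(dimethyl)silyl]oxy}-3-formylbut-2-enoate
Conditions: MeI, K2CO3, DMF, 0 °C
Reagents that add atoms: iodomethane, CI
Why: The γ-hydroxybutenolide is the ring tautomer of a cis-formyl acrylic acid, so carbonate opens it to the carboxylate and O-methylation (SN2 on MeI) traps the open (Z)-aldehyde ester, keeping the formyl group cis to the ester for later lactonisation.

Step 19
Reactants: 30 methyl (2Z)-4-{[tert-butyl(dimethyl)silyl]oxy}-3-formylbut-2-enoate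
Product: 33 (5R)-4-(hydroxymethyl)-5-(prop-2-en-1-yl)furan-2(5H)-one, via O-boryl hydroxy ester 31 (not isolated), via silyl-protected butenolide 32 (not isolated)
Conditions: allylB(pin), (R)-TRIP (5 mol %), toluene, −30 °C; then p-TsOH·H2O, MeOH, rt
Reagents that add atoms: allylboronic acid pinacol ester, C=CCB1OC(C)(C)C(C)(C)O1
Why: Chiral phosphoric acid catalysed allylboration (Antilla type) runs through a chair transition state with the catalyst hydrogen-bonded to the boronate oxygen and the formyl hydrogen, and the R catalyst (the enantiomer that gives (R)-1-phenylbut-3-en-1-ol from benzaldehyde) should deliver allyl to the Re face and set C16 as R; acidic methanol then cleaves the borate, closes the lactone onto the cis ester and removes the primary silyl ether without base, so the γ-centre cannot racemise.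

Step 20
Reactants: 25 2-methylidene-4-[(4aS,8aS)-2,5,5,8a-tetramethyl-3,4,4a,5,6,7,8,8a-octahydronaphthalen-1-yl]butanal; 33 (5R)-4-(hydroxymethyl)-5-(prop-2-en-1-yl)furan-2(5H)-one
Product: 34 (2E)-4-[(2R)-3-(hydroxymethyl)-5-oxo-2,5-dihydrofuran-2-yl]-2-{2-[(4aS,8aS)-2,5,5,8a-tetramethyl-3,4,4a,5,6,7,8,8a-octahydronaphthalen-1-yl]ethyl}but-2-enal (CNP0197865.2)
Conditions: Hoveyda–Grubbs II (10 mol %), CH2Cl2, 40 °C; 33 (2 equiv)
Reagents that add atoms: none
Why: Olefin cross-metathesis between the terminal alkene of 33 and the 1,1-disubstituted enal 25 (a partner that does not homodimerise) joins C13=C14 with loss of ethene; the tetrasubstituted C8=C9 and the electron-poor butenolide alkene are inert, the E enal (CHO trans to C15) is the thermodynamic product, no stereocentre is touched, and stereoisomers stemming from the minor enantiomer of either fragment are diastereomers of 34 that can be removed at this stage.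

**Compound list**

1 | 2,2,6-trimethylcyclohexan-1-one (racemic) | CC1CCCC(C)(C)C1=O | starting material
2 | lithium 2,6,6-trimethylcyclohex-1-en-1-olate | [Li+].[O-]C1=C(C)CCCC1(C)C | intermediate
3 | prop-2-en-1-yl 2,6,6-trimethylcyclohex-1-en-1-yl carbonate | C=CCOC(=O)OC1=C(C)CCCC1(C)C | intermediate
4 | (2R)-2,6,6-trimethyl-2-(prop-2-en-1-yl)cyclohexan-1-one | C=CC[C@@]1(C)CCCC(C)(C)C1=O | intermediate
5 | (2R)-2,6,6-trimethyl-2-[(1E)-prop-1-en-1-yl]cyclohexan-1-one | C/C=C/[C@@]1(C)CCCC(C)(C)C1=O | intermediate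
6 | secondary ozonide (1,2,4-trioxolane) of 5 | CC1OOC(O1)[C@@]1(C)CCCC(C)(C)C1=O | intermediate
7 | (1R)-1,3,3-trimethyl-2-oxocyclohexane-1-carbaldehyde | O=C[C@@]1(C)CCCC(C)(C)C1=O | intermediate
8 | pinacol borate ester of 9 | C=CC(C)C(OB1OC(C)(C)C(C)(C)O1)[C@@]1(C)CCCC(C)(C)C1=O | intermediate
9 | (2R)-2-(1-hydroxy-2-methylbut-3-en-1-yl)-2,6,6-trimethylcyclohexan-1-one (C8/C9 anti, both C9 epimers) | C=CC(C)C(O)[C@@]1(C)CCCC(C)(C)C1=O | intermediate
10 | (2R)-2-(1-{[tert-butyl(dimethyl)silyl]oxy}-2-methylbut-3-en-1-yl)-2,6,6-trimethylcyclohexan-1-one | C=CC(C)C(O[Si](C)(C)C(C)(C)C)[C@@]1(C)CCCC(C)(C)C1=O | intermediate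
11 | B-alkyl-9-BBN adduct of 10 (boron on C6) | CC(CCB1C2CCCC1CCC2)C(O[Si](C)(C)C(C)(C)C)[C@@]1(C)CCCC(C)(C)C1=O | intermediate
12 | (2R)-2-(1-{[tert-butyl(dimethyl)silyl]oxy}-4-hydroxy-2-methylbutyl)-2,6,6-trimethylcyclohexan-1-one | OCCC(C)C(O[Si](C)(C)C(C)(C)C)[C@@]1(C)CCCC(C)(C)C1=O | intermediate
13 | 4-{[tert-butyl(dimethyl)silyl]oxy}-3-methyl-4-[(1R)-1,3,3-trimethyl-2-oxocyclohexyl]butanal | O=CCC(C)C(O[Si](C)(C)C(C)(C)C)[C@@]1(C)CCCC(C)(C)C1=O | intermediate
14 | titanium pinacolate from 13 (C5/C6 diolate, drawn as the free diol) | CC(C)(C)[Si](C)(C)OC1[C@@]2(C)CCCC(C)(C)C2(O)C(O)CC1C | intermediate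
15 | tert-butyl(dimethyl){[(8aS)-2,5,5,8a-tetramethyl-1,2,3,5,6,7,8,8a-octahydronaphthalen-1-yl]oxy}silane | CC(C)(C)[Si](C)(C)OC1[C@@]2(C)CCCC(C)(C)C2=CCC1C | intermediate
16 | tert-butyl(dimethyl){[(4aS,8aS)-2,5,5,8a-tetramethyldecahydronaphthalen-1-yl]oxy}silane | CC(C)(C)[Si](C)(C)OC1[C@@]2(C)CCCC(C)(C)[C@@H]2CCC1C | intermediate
17 | (4aS,8aS)-2,5,5,8a-tetramethyldecahydronaphthalen-1-ol | OC1[C@@]2(C)CCCC(C)(C)[C@@H]2CCC1C | intermediate
18 | (4aS,8aS)-2,5,5,8a-tetramethyloctahydronaphthalen-1(2H)-one (C8 epimers) | O=C1[C@@]2(C)CCCC(C)(C)[C@@H]2CCC1C | intermediate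
19 | potassium (4aS,8aS)-2,5,5,8a-tetramethyl-3,4,4a,5,6,7,8,8a-octahydronaphthalen-1-olate | CC1=C([O-])[C@@]2(C)CCCC(C)(C)[C@@H]2CC1.[K+] | intermediate
20 | (4aS,8aS)-2,5,5,8a-tetramethyl-3,4,4a,5,6,7,8,8a-octahydronaphthalen-1-yl trifluoromethanesulfonate | CC1=C(OS(=O)(=O)C(F)(F)F)[C@@]2(C)CCCC(C)(C)[C@@H]2CC1 | intermediate
21 | 4,4-diethoxybut-1-ene | C=CCC(OCC)OCC | starting material
22 | 9-(4,4-diethoxybutyl)-9-borabicyclo[3.3.1]nonane | CCOC(CCCB1C2CCCC1CCC2)OCC | intermediate
23 | (4aS,8aS)-1-(4,4-diethoxybutyl)-2,5,5,8a-tetramethyl-3,4,4a,5,6,7,8,8a-octahydronaphthalene | CC1=C(CCCC(OCC)OCC)[C@@]2(C)CCCC(C)(C)[C@@H]2CC1 | intermediate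
24 | 4-[(4aS,8aS)-2,5,5,8a-tetramethyl-3,4,4a,5,6,7,8,8a-octahydronaphthalen-1-yl]butanal | CC1=C(CCCC=O)[C@@]2(C)CCCC(C)(C)[C@@H]2CC1 | intermediate
25 | 2-methylidene-4-[(4aS,8aS)-2,5,5,8a-tetramethyl-3,4,4a,5,6,7,8,8a-octahydronaphthalen-1-yl]butanal | CC1=C(CCC(=C)C=O)[C@@]2(C)CCCC(C)(C)[C@@H]2CC1 | intermediate
26 | furan-3-ylmethanol | OCc1ccoc1 | starting material
27 | tert-butyl(furan-3-ylmethoxy)dimethylsilane | CC(C)(C)[Si](C)(C)OCc1ccoc1 | intermediate
28 | 5-({[tert-butyl(dimethyl)silyl]oxy}methyl)-2,3,7-trioxabicyclo[2.2.1]hept-5-ene | CC(C)(C)[Si](C)(C)OCC1=CC2OOC1O2 | intermediate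
29 | 4-({[tert-butyl(dimethyl)silyl]oxy}methyl)-5-hydroxyfuran-2(5H)-one (racemic) | CC(C)(C)[Si](C)(C)OCC1=CC(=O)OC1O | intermediate
30 | methyl (2Z)-4-{[tert-butyl(dimethyl)silyl]oxy}-3-formylbut-2-enoate | COC(=O)/C=C(/CO[Si](C)(C)C(C)(C)C)C=O | intermediate
31 | methyl (2Z,4R)-3-({[tert-butyl(dimethyl)silyl]oxy}methyl)-4-[(4,4,5,5-tetramethyl-1,3,2-dioxaborolan-2-yl)oxy]hepta-2,6-dienoate | COC(=O)/C=C(/CO[Si](C)(C)C(C)(C)C)[C@H](OB1OC(C)(C)C(C)(C)O1)CC=C | intermediate
32 | (5R)-4-({[tert-butyl(dimethyl)silyl]oxy}methyl)-5-(prop-2-en-1-yl)furan-2(5H)-one | C=CC[C@H]1OC(=O)C=C1CO[Si](C)(C)C(C)(C)C | intermediate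
33 | (5R)-4-(hydroxymethyl)-5-(prop-2-en-1-yl)furan-2(5H)-one | C=CC[C@H]1OC(=O)C=C1CO | intermediate
34 | (2E)-4-[(2R)-3-(hydroxymethyl)-5-oxo-2,5-dihydrofuran-2-yl]-2-{2-[(4aS,8aS)-2,5,5,8a-tetramethyl-3,4,4a,5,6,7,8,8a-octahydronaphthalen-1-yl]ethyl}but-2-enal (CNP0197865.2) | CC1=C(CC/C(C=O)=C\C[C@H]2OC(=O)C=C2CO)[C@@]2(C)CCCC(C)(C)[C@@H]2CC1 | target

**Step count and risks**

Total: 20 steps. Longest linear sequence: 16 steps (steps 1–15 and 20).

Step 9. The ketone between two quaternary carbons may be too slow in pinacolate formation, so that the aldehyde is consumed by intermolecular coupling or simple reduction. Fallback (polarity reversal at C6 in place of double carbonyl reduction): from primary alcohol 12, Appel iodination (I2, PPh3, imidazole) should give the primary iodide F1. SmI2/HMPA in THF then reduces the C–I bond to an organosamarium that adds to the C5 ketone (intramolecular Barbier reaction, six-membered ring) to give the tertiary decalinol F2. Dehydration with SOCl2/pyridine can only take a hydrogen from C6 and therefore comes back to alkene 15.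

Step 13. Oxidative addition and transmetalation at the tetrasubstituted triflate next to quaternary C10 may be slow, so that the alkylborane is lost by protodeboronation or β-hydride elimination. Fallback (C11–C12 bond by sp3–sp3 coupling instead): from triflate 20, Pd-catalysed methoxycarbonylation (Pd(OAc)2, dppp, CO, MeOH, Et3N) should give the unsaturated methyl ester F3. DIBAL-H gives the allylic alcohol F4 and PBr3 the allylic bromide F5. Li2CuCl4-catalysed coupling with [2-(1,3-dioxolan-2-yl)ethyl]magnesium bromide gives the dioxolane F6, and PPTS in wet acetone comes back to aldehyde 24.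

Step 20. The hindered 1,1-disubstituted enal may not enter the catalytic cycle, leaving homodimerisation of 33 and double-bond migration as the main processes. Fallback (Wittig olefination instead of metathesis): from butenolide 33, ozonolysis (O3, then Me2S) should give the aldehyde F7, in equilibrium with its six-membered lactol. From aldehyde 24, enamine-mediated α-bromination (cat. pyrrolidine, 4,4-dibromo-2,6-di-tert-butylcyclohexa-2,5-dienone) gives the α-bromo aldehyde F8, and PPh3 followed by Et3N the stabilised formyl ylide F9. Heating F9 with F7 in toluene should give the E enal directly, which is target 34.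

Further compounds
F1 | step 9 | (2R)-2-(1-{[tert-butyl(dimethyl)silyl]oxy}-4-iodo-2-methylbutyl)-2,6,6-trimethylcyclohexan-1-one | ICCC(C)C(O[Si](C)(C)C(C)(C)C)[C@@]1(C)CCCC(C)(C)C1=O
F2 | step 9 | 1-{[tert-butyl(dimethyl)silyl]oxy}-2,5,5,8a-tetramethyloctahydronaphthalen-4a(2H)-ol (C10 as in 13, C5 either epimer) | CC(C)(C)[Si](C)(C)OC1[C@@]2(C)CCCC(C)(C)C2(O)CCC1C
F3 | step 13 | methyl (4aS,8aS)-2,5,5,8a-tetramethyl-3,4,4a,5,6,7,8,8a-octahydronaphthalene-1-carboxylate | CC1=C(C(=O)OC)[C@@]2(C)CCCC(C)(C)[C@@H]2CC1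
F4 | step 13 | [(4aS,8aS)-2,5,5,8a-tetramethyl-3,4,4a,5,6,7,8,8a-octahydronaphthalen-1-yl]methanol | CC1=C(CO)[C@@]2(C)CCCC(C)(C)[C@@H]2CC1
F5 | step 13 | (4aS,8aS)-1-(bromomethyl)-2,5,5,8a-tetramethyl-3,4,4a,5,6,7,8,8a-octahydronaphthalene | CC1=C(CBr)[C@@]2(C)CCCC(C)(C)[C@@H]2CC1
F6 | step 13 | 2-{3-[(4aS,8aS)-2,5,5,8a-tetramethyl-3,4,4a,5,6,7,8,8a-octahydronaphthalen-1-yl]propyl}-1,3-dioxolane | CC1=C(CCCC3OCCO3)[C@@]2(C)CCCC(C)(C)[C@@H]2CC1
F7 | step 20 | [(2R)-3-(hydroxymethyl)-5-oxo-2,5-dihydrofuran-2-yl]acetaldehyde | O=CC[C@H]1OC(=O)C=C1CO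
F8 | step 20 | 2-bromo-4-[(4aS,8aS)-2,5,5,8a-tetramethyl-3,4,4a,5,6,7,8,8a-octahydronaphthalen-1-yl]butanal (C2 either epimer) | CC1=C(CCC(Br)C=O)[C@@]2(C)CCCC(C)(C)[C@@H]2CC1
F9 | step 20 | 4-[(4aS,8aS)-2,5,5,8a-tetramethyl-3,4,4a,5,6,7,8,8a-octahydronaphthalen-1-yl]-2-(triphenyl-λ5-phosphanylidene)butanal | CC1=C(CCC(C=O)=P(c3ccccc3)(c3ccccc3)c3ccccc3)[C@@]2(C)CCCC(C)(C)[C@@H]2CC1
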